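**Plan**

1. Numbering used: furanone O1, C2 (C=O), C3 (CH), C4 (aryl-bearing), C5; benzylidene carbon C6; Ar = 3,5-dibromo-4-methoxyphenyl.
2. Retrosynthesis: cut the two O–CH3 bonds (masked phenols); then C2–C3 together with O1–C2, which removes the lactone carbonyl as a one-carbon carbonic acid unit and leaves the enone ArCH2–CO–C(Ar)=CH2; then C3=C4 (methylene) to the symmetrical ketone ArCH2–CO–CH2Ar; then C4–C5 to two molecules of one arylacetic acid.
3. Enabling feature: C2 and C5 are 1,4-related oxidised carbons, so C3 (β to the C5 carbonyl in the open chain) is an acceptor like C2. A phosphine turns C3 into an ylide donor; C4 carries no hydrogen, so the enolate can only be O-acylated; the benzylic C6–H lets the phosphine leave again.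
4. Forward order: bromination and O-methylation of the arylacetic acid, chain joined by decarboxylative self-condensation, methylenation, then the furanone (the only ring made) is closed at C2–C3 in one flask, then demethylation.
5. Stereochemistry: there is no stereocentre; the Z C5=C6 bond arises in the last elimination of the ring-forming step and is also the thermodynamic isomer.

Key step: step 5

Remark: the target is taken as the Z isomer written in its SMILES (C6 aryl syn to O1); stereocentres in intermediates are racemic and are lost again.

**Route**

Step 1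
Reactants: 1 4-hydroxyphenylacetic acid
Product: 2 2-(3,5-dibromo-4-hydroxyphenyl)acetic acid
Conditions: Br2 (2.1 equiv), AcOH, rt
Reagents that add atoms: bromine, BrBr
Why: Electrophilic aromatic bromination in which the hydroxyl group directs to both ortho positions and the para position is blocked, so only the 3,5-dibromide is expected.

Step 2
Reactants: 2 2-(3,5-dibromo-4-hydroxyphenyl)acetic acid
Product: 4 2-(3,5-dibromo-4-methoxyphenyl)acetic acid, via methyl ester 3 (not isolated)
Conditions: MeI (3 equiv), K2CO3 (3 equiv), DMF, rt; then 2 M aq NaOH, MeOH, 50 °C; aq HCl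
Reagents that add atoms: iodomethane, CI; sodium hydroxide, [Na+].[OH-]
Why: Williamson-type O-methylation of the phenoxide and the carboxylate, followed by saponification of the methyl ester only, should leave the hindered aryl methyl ether and the aryl bromides untouched.

Step 3
Reactants: 4 2-(3,5-dibromo-4-methoxyphenyl)acetic acid (two molecules)
Product: 5 1,3-bis(3,5-dibromo-4-methoxyphenyl)propan-2-one
Conditions: DCC (0.55 equiv), DMAP (0.25 equiv), CH2Cl2, rt
Reagents that add atoms: none
Why: Carbodiimide/DMAP-mediated decarboxylative self-condensation of an arylacetic acid, in which the activated acid is C-acylated through its ketene or enolate form and the β-keto acid derivative loses CO2, is a known way to symmetrical 1,3-diarylacetones.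

Step 4
Reactants: 5 1,3-bis(3,5-dibromo-4-methoxyphenyl)propan-2-one
Product: 7 1,3-bis(3,5-dibromo-4-methoxyphenyl)but-3-en-2-one, via Mannich base 6 (not isolated)
Conditions: Me2NCH2NMe2 (1.1 equiv), Ac2O (2.5 equiv), DMF, 0 → 50 °C
Reagents that add atoms: bis(dimethylamino)methane, CN(C)CN(C)C
Why: Mannich reaction of the ketone enol with the iminium acetate formed from the aminal and Ac2O, then E1cB loss of dimethylamine (trapped as its acetamide) from the acidic benzylic position, is the established α-methylenation of benzyl ketones and is limited to one side by using about one equivalent of aminal.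

Step 5
Reactants: 7 1,3-bis(3,5-dibromo-4-methoxyphenyl)but-3-en-2-one
Product: 10 (Z)-4-(3,5-dibromo-4-methoxyphenyl)-5-[(3,5-dibromo-4-methoxyphenyl)methylidene]furan-2(5H)-one, via phosphonium enol carbonate 8 (not isolated), via ylide lactone 9 (not isolated)
Conditions: PBu3 (1.0 equiv), 4-O2NC6H4OCOCl (1.05 equiv), THF, −20 → 0 °C; then Et3N (2.5 equiv), 0 °C → rt; then 65 °C
Reagents that add atoms: 4-nitrophenyl chloroformate, O=C(Cl)Oc1ccc(cc1)[N+](=O)[O-]; tributylphosphine, CCCCP(CCCC)CCCC (its atoms stay only in 8 and 9)
Why: Proposed new method: PBu3 should add to the unsubstituted C3 of enone 7, and the β-phosphonio enolate, held cis by the P+/O− contact, should be O-acylated at once by the chloroformate to give 8; Et3N then forms the allylic ylide at C3, the former acceptor carbon now a donor, which attacks the carbonate carbonyl in a 5-exo-trig closure that makes the C2–C3 bond and the furanone ring, with 4-nitrophenoxide leaving to give the ester-stabilised ylide 9. On warming, reprotonation of 9 at C3 by the ammonium/nitrophenol buffer and removal of the benzylic C6–H should trigger a 1,4-elimination that moves C4=C5 to C3=C4, creates C5=C6 and releases the phosphine unchanged. The closest known reactions are the phosphine addition/O-acylation/ylide sequence that converts enones and acid chlorides into furans by intramolecular Wittig reaction, the C-acylation of phosphonium ylides by chloroformates and active esters, and the thermal loss of a phosphine from stabilised ylides after a proton shift; new here are the carbonate as one-carbon partner and the vinylogous elimination. No stereocentre is formed, and the C5=C6 bond should be Z because the C6 aryl avoids the C4 aryl in the elimination and the Z isomer is also the thermodynamic one. The selectivities needed are O- over C-acylation of the enolate (secured by the fully substituted C4), acyl substitution over Wittig olefination at the carbonate (secured by the 4-nitrophenoxide leaving group, and any O-to-C acyl shift re-closes to the same lactone), and ylide formation at C3 before premature loss of phosphine from 8 (C3–H next to phosphorus is the more acidic site, and the cyclisation is run cold before heating).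

Step 6
Reactants: 10 (Z)-4-(3,5-dibromo-4-methoxyphenyl)-5-[(3,5-dibromo-4-methoxyphenyl)methylidene]furan-2(5H)-one
Product: 11 rubrolide A, (Z)-4-(3,5-dibromo-4-hydroxyphenyl)-5-[(3,5-dibromo-4-hydroxyphenyl)methylidene]furan-2(5H)-one
Conditions: BBr3 (6 equiv), CH2Cl2, −78 °C → rt; then H2O
Reagents that add atoms: none
Why: Lewis-acid cleavage of aryl methyl ethers by BBr3 (bromide attacks the methyl group of the boron-complexed ether) is the standard last step for ylidenebutenolides of this class and should leave the lactone and the Z alkene unchanged.

**Compound list**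

1 | 4-hydroxyphenylacetic acid | OC(=O)Cc1ccc(O)cc1 | starting material
2 | 2-(3,5-dibromo-4-hydroxyphenyl)acetic acid | OC(=O)Cc1cc(Br)c(O)c(Br)c1 | intermediate
3 | methyl 2-(3,5-dibromo-4-methoxyphenyl)acetate | COC(=O)Cc1cc(Br)c(OC)c(Br)c1 | intermediate
4 | 2-(3,5-dibromo-4-methoxyphenyl)acetic acid | OC(=O)Cc1cc(Br)c(OC)c(Br)c1 | intermediate
5 | 1,3-bis(3,5-dibromo-4-methoxyphenyl)propan-2-one | O=C(Cc1cc(Br)c(OC)c(Br)c1)Cc1cc(Br)c(OC)c(Br)c1 | intermediate
6 | 1,3-bis(3,5-dibromo-4-methoxyphenyl)-4-(dimethylamino)butan-2-one (racemic Mannich base) | CN(C)CC(c1cc(Br)c(OC)c(Br)c1)C(=O)Cc1cc(Br)c(OC)c(Br)c1 | intermediate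
7 | 1,3-bis(3,5-dibromo-4-methoxyphenyl)but-3-en-2-one | C=C(c1cc(Br)c(OC)c(Br)c1)C(=O)Cc1cc(Br)c(OC)c(Br)c1 | intermediate
8 | tributyl[(2Z)-2,4-bis(3,5-dibromo-4-methoxyphenyl)-3-{[(4-nitrophenoxy)carbonyl]oxy}but-2-en-1-yl]phosphonium chloride | CCCC[P+](CCCC)(CCCC)C/C(c1cc(Br)c(OC)c(Br)c1)=C(/Cc1cc(Br)c(OC)c(Br)c1)OC(=O)Oc1ccc(cc1)[N+](=O)[O-].[Cl-] | intermediate
9 | 4-(3,5-dibromo-4-methoxyphenyl)-5-[(3,5-dibromo-4-methoxyphenyl)methyl]-3-(tributyl-λ5-phosphanylidene)furan-2(3H)-one | CCCCP(CCCC)(CCCC)=C1C(=O)OC(Cc2cc(Br)c(OC)c(Br)c2)=C1c1cc(Br)c(OC)c(Br)c1 | intermediate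
10 | (Z)-4-(3,5-dibromo-4-methoxyphenyl)-5-[(3,5-dibromo-4-methoxyphenyl)methylidene]furan-2(5H)-one (rubrolide A dimethyl ether) | O=C1C=C(c2cc(Br)c(OC)c(Br)c2)/C(=C/c2cc(Br)c(OC)c(Br)c2)O1 | intermediate
11 | rubrolide A, (Z)-4-(3,5-dibromo-4-hydroxyphenyl)-5-[(3,5-dibromo-4-hydroxyphenyl)methylidene]furan-2(5H)-one | O=C1C=C(c2cc(Br)c(O)c(Br)c2)/C(=C/c2cc(Br)c(O)c(Br)c2)O1 | target

**Summary and risks**

Total step count: 6. Longest linear sequence: 6 steps (1 to 11).

Steps most likely to fail:

1. Step 5. The ester-stabilised ylide may resist the proton shift and loss of phosphine and so become the end point, or the zwitterion may add to a second enone molecule before it is acylated. Fallback by known chemistry, setting out from 5: acid-catalysed aldol condensation with glyoxylic acid monohydrate (85% H3PO4, 90 °C) should give, after lactonisation of the cis keto acid, the racemic 4-aryl-5-(arylmethyl)-5-hydroxyfuran-2(5H)-one F1. Dehydration (TsOH, toluene, reflux with removal of water) should give the Z ylidenebutenolide and comes back to the route at 10. Here the ring is made through C3=C4 and O1–C2 instead.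

2. Step 4. A second Mannich reaction at the other benzylic carbon and oligomerisation of the enone on concentration may erode the material. Fallback, setting out from 5: dimethyl(methylidene)ammonium iodide (CH2=NMe2+ I−) in MeCN at 50 °C should give the Mannich base 6, here isolated. MeI then gives the crystalline [2,4-bis(3,5-dibromo-4-methoxyphenyl)-3-oxobutyl]trimethylammonium iodide F2, and crystallisation removes doubly aminomethylated material. Treatment of F2 with Et3N (1 equiv) in THF at 0 °C sets the enone free in solution just before use, so the route is rejoined at 7 without isolating it.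

3. Step 3. The activated acid may be diverted by O-to-N acyl shift to the N-acylurea, or may stop at the symmetrical anhydride. Fallback, setting out from 3 (isolated by leaving out the hydroxide stage of step 2): Claisen self-condensation (NaH, THF, 0 °C → rt) should give methyl 2,4-bis(3,5-dibromo-4-methoxyphenyl)-3-oxobutanoate F3. Hydrolysis and decarboxylation (AcOH, aq HCl, 100 °C) then comes back to the route at 5.

**Further compounds**

F1 | step 5 | 4-(3,5-dibromo-4-methoxyphenyl)-5-[(3,5-dibromo-4-methoxyphenyl)methyl]-5-hydroxyfuran-2(5H)-one (racemic) | O=C1C=C(c2cc(Br)c(OC)c(Br)c2)C(O)(Cc2cc(Br)c(OC)c(Br)c2)O1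
F2 | step 4 | [2,4-bis(3,5-dibromo-4-methoxyphenyl)-3-oxobutyl]trimethylammonium iodide (racemic) | C[N+](C)(C)CC(c1cc(Br)c(OC)c(Br)c1)C(=O)Cc1cc(Br)c(OC)c(Br)c1.[I-]
F3 | step 3 | methyl 2,4-bis(3,5-dibromo-4-methoxyphenyl)-3-oxobutanoate (racemic) | COC(=O)C(c1cc(Br)c(OC)c(Br)c1)C(=O)Cc1cc(Br)c(OC)c(Br)c1
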